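**Strategy**

Ring A (C1–C5, C10) is disconnected across C2–C3 and C5–C10. C10 and C2 both flank C1, and C5 and C3 both flank C4, the carbon bearing the two hydroxymethyl groups; a carbonyl at C1 and a carboxyl at C4 therefore turn ring A into a ketone α,α′-bis-nucleophile plus a 2-(acetoxymethyl)enoate bis-electrophile. In one base-mediated operation the acyclic keto ester 12 closes ring B (Michael addition of C10 to C5), loses acetate, and closes ring A (Michael addition of C2 to C3), setting C5 and quaternary C10 from C9. The C1 carbonyl is then removed, and C4 gains its second hydroxymethyl group.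

Key step: step 9

Remark: labdane numbering is used for every intermediate (C1–C10 decalin carbons, C11–C16 side chain, C17 on C8, C18 and C19 on C4, C20 the methyl on C10). Centres drawn without configuration (C10 in 7–12, C1 in 8, C5 in 11) are deliberate epimer mixtures that are erased later.

**Route**

Step 1
Reactants: 1 3-[(tert-butyldimethylsilyl)oxy]propanal; 2 pent-1-en-3-one (ethyl vinyl ketone)
Product: 3 (R)-2-{[(tert-butyldimethylsilyl)oxy]methyl}-5-oxoheptanal
Conditions: (R)-α,α-diphenylprolinol trimethylsilyl ether (5 mol %), ethyl 3,4-dihydroxybenzoate (20 mol %), neat, 4 °C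
Reagents that add atoms: none
Why: Enamine-catalysed asymmetric Michael addition of an aldehyde to a vinyl ketone; the diarylprolinol silyl ether blocks one face of the (E)-enamine, and the (R)-catalyst is chosen because, by analogy with related additions, it should give C8 with the configuration needed in the target.

Step 2
Reactants: 3 (R)-2-{[(tert-butyldimethylsilyl)oxy]methyl}-5-oxoheptanal
Product: 4 (S)-4-{[(tert-butyldimethylsilyl)oxy]methyl}-2-methylcyclohex-2-en-1-one
Conditions: LiOH·H2O (10 mol %), i-PrOH, rt
Reagents that add atoms: none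
Why: Intramolecular aldol condensation (Robinson-type cyclodehydration): only the C10 methylene of the ethyl ketone reaches the aldehyde through a six-membered ring, and catalytic hydroxide should be mild enough to leave C8 and the silyloxy group intact.

Step 3
Reactants: 4 (S)-4-{[(tert-butyldimethylsilyl)oxy]methyl}-2-methylcyclohex-2-en-1-one
Product: 6 (2R,3R,4S)-2-acetyl-3-ethenyl-4-{[(tert-butyldimethylsilyl)oxy]methyl}-2-methylcyclohexan-1-one, via bromomagnesium enolate 5 (not isolated)
Conditions: CH2=CHMgBr, CuBr·SMe2 (20 mol %), THF, −40 °C; then 1-acetylbenzotriazole, −40 °C to rt; aq. NH4Cl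
Reagents that add atoms: vinylmagnesium bromide (C=C[Mg]Br); 1-acetyl-1H-benzotriazole (CC(=O)n1nnc2ccccc12)
Why: Copper-catalysed conjugate addition should occur trans to the C8 substituent and so set C9, and the regiodefined enolate is then C-acylated by the N-acylbenzotriazole; the configuration formed at C10 does not matter because step 4 erases it.

Step 4
Reactants: 6 (2R,3R,4S)-2-acetyl-3-ethenyl-4-{[(tert-butyldimethylsilyl)oxy]methyl}-2-methylcyclohexan-1-one
Product: 7 methyl (4S,5R)-4-{[(tert-butyldimethylsilyl)oxy]methyl}-5-ethenyl-6-methyl-7-oxooctanoate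
Conditions: NaOMe (0.2 equiv), MeOH, 0 °C to rt
Reagents that add atoms: methanol (CO)
Why: Retro-Claisen cleavage of a non-enolisable β-diketone: methoxide should add to the more electrophilic ring carbonyl C5 and expel the acetyl-stabilised C10 carbanion, opening the ring between C5 and C10 to the acyclic keto ester with C8 and C9 untouched.

Step 5
Reactants: 7 methyl (4S,5R)-4-{[(tert-butyldimethylsilyl)oxy]methyl}-5-ethenyl-6-methyl-7-oxooctanoate
Product: 8 (4S,5R)-4-{[(tert-butyldimethylsilyl)oxy]methyl}-5-ethenyl-6-methyloctane-1,7-diol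
Conditions: LiAlH4, THF, 0 °C
Reagents that add atoms: none
Why: Hydride reduction of both ester and ketone avoids having to distinguish the two carbonyl groups on the way to the C5 aldehyde; the uncontrolled carbinol centre at C1 is oxidised again in step 6.

Step 6
Reactants: 8 (4S,5R)-4-{[(tert-butyldimethylsilyl)oxy]methyl}-5-ethenyl-6-methyloctane-1,7-diol
Product: 9 (4S,5R)-4-{[(tert-butyldimethylsilyl)oxy]methyl}-5-ethenyl-6-methyl-7-oxooctanal
Conditions: Dess–Martin periodinane, CH2Cl2, rt
Reagents that add atoms: none
Why: Dess–Martin oxidation of the primary and the secondary alcohol gives the keto aldehyde under near-neutral conditions that should spare the silyl ether and C9.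

Step 7
Reactants: 9 (4S,5R)-4-{[(tert-butyldimethylsilyl)oxy]methyl}-5-ethenyl-6-methyl-7-oxooctanal; 10 methyl acrylate
Product: 11 methyl (6S,7R)-6-{[(tert-butyldimethylsilyl)oxy]methyl}-7-ethenyl-3-hydroxy-8-methyl-2-methylidene-9-oxodecanoate
Conditions: DABCO (0.5 equiv), MeOH, rt
Reagents that add atoms: none
Why: Morita–Baylis–Hillman reaction: the DABCO–acrylate zwitterion should add to the aldehyde only (the hindered methyl ketone is inert), installing C3, C4 and the C4 carboxyl; the new carbinol centre C5 becomes sp2 in step 8.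

Step 8
Reactants: 11 methyl (6S,7R)-6-{[(tert-butyldimethylsilyl)oxy]methyl}-7-ethenyl-3-hydroxy-8-methyl-2-methylidene-9-oxodecanoate
Product: 12 methyl (2E,6S,7R)-2-(acetoxymethyl)-6-{[(tert-butyldimethylsilyl)oxy]methyl}-7-ethenyl-8-methyl-9-oxodec-2-enoate
Conditions: Ac2O, Me3SiOSO2CF3 (5 mol %), CH2Cl2, 0 °C
Reagents that add atoms: acetic anhydride (CC(=O)OC(C)=O)
Why: Acetylation with Lewis-acid-promoted 1,3-transposition of the allylic acetate should give the thermodynamically preferred conjugated (2E)-2-(acetoxymethyl)enoate, the isomer that accepts a nucleophile at C5.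

Step 9
Reactants: 12 methyl (2E,6S,7R)-2-(acetoxymethyl)-6-{[(tert-butyldimethylsilyl)oxy]methyl}-7-ethenyl-8-methyl-9-oxodec-2-enoate
Product: 14 methyl 5-ethenyl-6-{[(tert-butyldimethylsilyl)oxy]methyl}-4a-methyl-4-oxodecahydronaphthalene-1-carboxylate (trans-fused; ester equatorial; configuration as in the SMILES), via acrylate ketone 13 (not isolated)
Conditions: KOt-Bu (1.2 equiv), THF/t-BuOH (10:1), −30 °C to rt; aq. NH4Cl
Reagents that add atoms: none
Why: KOt-Bu equilibrates the ketone enolates; only the C10 enolate can reach C5 through a six-membered transition state (6-exo-trig Michael addition closing ring B), the resulting ester enolate expels acetate (E1cB) to unveil the 2-substituted acrylate 13, and the C2 enolate then adds to C3 (6-endo-trig Michael addition closing ring A). This is the intramolecular form of the α,α′-annulation of ketones with 2-(acyloxymethyl)acrylates (Michael addition, elimination, Michael addition). C10 should be set from C9 by allylic 1,3-strain in the tetrasubstituted enolate: the C9–H bond eclipses the enolate double bond, C5 arrives on the face that carries C8, and C1 ends up anti to C8 (equatorial) with the methyl axial; the enoate should react likewise with C4 equatorial, so C5–H is trans to the methyl, ring A closes trans-fused, and C4 is protonated under equilibrating conditions to the equatorial ester. The step needs Michael addition to win over γ-deprotonation at C6 with 1,4-loss of acetate and over Claisen acylation; the low temperature, the acetate being a poor leaving group for direct substitution, and the fact that only six-membered closures are available are meant to secure this.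

Step 10
Reactants: 14 methyl 5-ethenyl-6-{[(tert-butyldimethylsilyl)oxy]methyl}-4a-methyl-4-oxodecahydronaphthalene-1-carboxylate
Product: 16 5-ethenyl-6-(hydroxymethyl)-4a-methyldecahydronaphthalene-1-carboxylic acid (trans-fused; carboxyl equatorial), via hydrazone 15 (not isolated)
Conditions: N2H4·H2O, KOH, diethylene glycol, Ar, 130 °C then 200 °C; aq. HCl
Reagents that add atoms: potassium hydroxide ([K+].[OH-])
Why: Wolff–Kishner reduction (Huang–Minlon modification) removes the C1 carbonyl that served as activating group; the hot hydroxide should also saponify the ester and cleave the silyl ether, both wanted here, and C4 should settle as the equatorial carboxylate.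

Step 11
Reactants: 16 5-ethenyl-6-(hydroxymethyl)-4a-methyldecahydronaphthalene-1-carboxylic acid
Product: 17 5-ethenyl-1,6-bis(hydroxymethyl)-4a-methyldecahydronaphthalene-1-carboxylic acid (carboxyl axial and cis to the angular methyl)
Conditions: LiN(i-Pr)2 (3.5 equiv), THF, −78 to 40 °C; then CH2O (gas), −78 °C to rt; aq. HCl
Reagents that add atoms: formaldehyde (C=O)
Why: α-Deprotonation of the lithium carboxylate gives an enediolate that should undergo aldol addition to formaldehyde from the face opposite the axial C10 methyl, creating quaternary C4; its configuration becomes irrelevant after step 12.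

Step 12
Reactants: 17 5-ethenyl-1,6-bis(hydroxymethyl)-4a-methyldecahydronaphthalene-1-carboxylic acid
Product: 18 [(1R,2S,4aS,8aS)-1-ethenyl-8a-methyloctahydronaphthalene-2,5,5(1H)-triyl]trimethanol
Conditions: LiAlH4, THF, reflux
Reagents that add atoms: none
Why: Hydride reduction of the carboxylic acid to the primary alcohol makes the two C4 substituents identical, so C4 is no longer a stereocentre.

Step 13
Reactants: 18 [(1R,2S,4aS,8aS)-1-ethenyl-8a-methyloctahydronaphthalene-2,5,5(1H)-triyl]trimethanol; 19 3-bromofuran-2(5H)-one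
Product: 21 3-{2-[(1R,2S,4aS,8aS)-2,5,5-tris(hydroxymethyl)-8a-methyldecahydronaphthalen-1-yl]ethyl}furan-2(5H)-one (the target), via alkylborane 20 (not isolated)
Conditions: 9-BBN dimer (excess), THF, rt; then 19, PdCl2(dppf) (5 mol %), K3PO4 (aq), DMF, rt
Reagents that add atoms: none
Why: Anti-Markovnikov hydroboration of the terminal vinyl group followed by B-alkyl Suzuki–Miyaura coupling with the α-bromobutenolide forms C12–C13; excess borane should tolerate the free hydroxyl groups (the O–B bonds are hydrolysed by the aqueous base) and the mild phosphate base should spare the butenolide.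

**Compound list**

1 | 3-[(tert-butyldimethylsilyl)oxy]propanal | O=CCCO[Si](C)(C)C(C)(C)C | starting material
2 | pent-1-en-3-one (ethyl vinyl ketone) | C=CC(=O)CC | starting material
3 | (R)-2-{[(tert-butyldimethylsilyl)oxy]methyl}-5-oxoheptanal | O=C[C@@H](CO[Si](C)(C)C(C)(C)C)CCC(=O)CC | intermediate
4 | (S)-4-{[(tert-butyldimethylsilyl)oxy]methyl}-2-methylcyclohex-2-en-1-one | CC1=C[C@@H](CO[Si](C)(C)C(C)(C)C)CCC1=O | intermediate
5 | bromomagnesium enolate of (3R,4S)-3-ethenyl-4-{[(tert-butyldimethylsilyl)oxy]methyl}-2-methylcyclohexanone | CC1=C(O[Mg]Br)CC[C@H](CO[Si](C)(C)C(C)(C)C)[C@H]1C=C | intermediate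
6 | (2R,3R,4S)-2-acetyl-3-ethenyl-4-{[(tert-butyldimethylsilyl)oxy]methyl}-2-methylcyclohexan-1-one | C[C@@]1(C(C)=O)C(=O)CC[C@H](CO[Si](C)(C)C(C)(C)C)[C@H]1C=C | intermediate
7 | methyl (4S,5R)-4-{[(tert-butyldimethylsilyl)oxy]methyl}-5-ethenyl-6-methyl-7-oxooctanoate (C6 epimers) | CC(=O)C(C)[C@H](C=C)[C@@H](CO[Si](C)(C)C(C)(C)C)CCC(=O)OC | intermediate
8 | (4S,5R)-4-{[(tert-butyldimethylsilyl)oxy]methyl}-5-ethenyl-6-methyloctane-1,7-diol (C6 and C7 epimers) | CC(O)C(C)[C@H](C=C)[C@@H](CO[Si](C)(C)C(C)(C)C)CCCO | intermediate
9 | (4S,5R)-4-{[(tert-butyldimethylsilyl)oxy]methyl}-5-ethenyl-6-methyl-7-oxooctanal (C6 epimers) | CC(=O)C(C)[C@H](C=C)[C@@H](CO[Si](C)(C)C(C)(C)C)CCC=O | intermediate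
10 | methyl acrylate | C=CC(=O)OC | starting material
11 | methyl (6S,7R)-6-{[(tert-butyldimethylsilyl)oxy]methyl}-7-ethenyl-3-hydroxy-8-methyl-2-methylidene-9-oxodecanoate (C3 and C8 epimers) | CC(=O)C(C)[C@H](C=C)[C@@H](CO[Si](C)(C)C(C)(C)C)CCC(O)C(=C)C(=O)OC | intermediate
12 | methyl (2E,6S,7R)-2-(acetoxymethyl)-6-{[(tert-butyldimethylsilyl)oxy]methyl}-7-ethenyl-8-methyl-9-oxodec-2-enoate (C8 epimers) | CC(=O)C(C)[C@H](C=C)[C@@H](CO[Si](C)(C)C(C)(C)C)CC/C=C(\COC(C)=O)C(=O)OC | intermediate
13 | methyl 2-[2-acetyl-3-ethenyl-4-{[(tert-butyldimethylsilyl)oxy]methyl}-2-methylcyclohexyl]prop-2-enoate (ring B closed; acetyl and acrylate trans-diequatorial; methyl axial) | C[C@@]1(C(C)=O)[C@@H](C(=C)C(=O)OC)CC[C@H](CO[Si](C)(C)C(C)(C)C)[C@H]1C=C | intermediate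
14 | methyl 5-ethenyl-6-{[(tert-butyldimethylsilyl)oxy]methyl}-4a-methyl-4-oxodecahydronaphthalene-1-carboxylate (trans-fused; ester equatorial) | C[C@@]12C(=O)CC[C@H](C(=O)OC)[C@H]1CC[C@H](CO[Si](C)(C)C(C)(C)C)[C@H]2C=C | intermediate
15 | hydrazone of 14 at the C1 carbonyl | C[C@@]12C(=NN)CC[C@H](C(=O)OC)[C@H]1CC[C@H](CO[Si](C)(C)C(C)(C)C)[C@H]2C=C | intermediate
16 | 5-ethenyl-6-(hydroxymethyl)-4a-methyldecahydronaphthalene-1-carboxylic acid (trans-fused; carboxyl equatorial) | C[C@@]12CCC[C@H](C(=O)O)[C@H]1CC[C@H](CO)[C@H]2C=C | intermediate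
17 | 5-ethenyl-1,6-bis(hydroxymethyl)-4a-methyldecahydronaphthalene-1-carboxylic acid (carboxyl axial) | C[C@@]12CCC[C@@](CO)(C(=O)O)[C@H]1CC[C@H](CO)[C@H]2C=C | intermediate
18 | [(1R,2S,4aS,8aS)-1-ethenyl-8a-methyloctahydronaphthalene-2,5,5(1H)-triyl]trimethanol | C[C@@]12CCCC(CO)(CO)[C@H]1CC[C@H](CO)[C@H]2C=C | intermediate
19 | 3-bromofuran-2(5H)-one | O=C1OCC=C1Br | starting material
20 | B-alkyl-9-borabicyclo[3.3.1]nonane from hydroboration of 18 at C12 | C[C@@]12CCCC(CO)(CO)[C@H]1CC[C@H](CO)[C@H]2CCB1C2CCCC1CCC2 | intermediate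
21 | 3-{2-[(1R,2S,4aS,8aS)-2,5,5-tris(hydroxymethyl)-8a-methyldecahydronaphthalen-1-yl]ethyl}furan-2(5H)-one | C[C@@]12CCCC(CO)(CO)[C@H]1CC[C@H](CO)[C@H]2CCC1=CCOC1=O | target

**Step count and risks**

Total step count: 13. Longest linear sequence: 13.

Steps most likely to fail:

1. Step 9 (key step). The base may deprotonate C6 (γ to the enoate) and trigger 1,4-loss of acetate to a diene before the hindered C10 enolate adds to C5, and facial control at C10 may be incomplete. The fallback changes to Lewis-acid activation in two stages. It sets out from 12: TMSCl, NaI and Et3N in MeCN should give the tetrasubstituted trimethylsilyl enol ether F1. Catalytic Me3SiOSO2CF3 (or TiCl4) in CH2Cl2 at −78 °C then triggers a Mukaiyama–Michael addition of C10 to C5 with loss of trimethylsilyl acetate, giving 13, which is now isolated. With the leaving group gone, LiN(SiMe3)2 in THF forms the C2 enolate, which closes ring A, and the route is rejoined at 14.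

2. Step 3. The hindered tetrasubstituted enolate may be acylated on oxygen instead of carbon. The fallback sets out from 4: the same conjugate addition is quenched with TMSCl to give the silyl enol ether F2. A Mukaiyama aldol addition to acetaldehyde (BF3·OEt2, CH2Cl2, −78 °C) then gives the β-hydroxy ketone F3, and Dess–Martin oxidation rejoins the route at 6.

3. Step 10. Hydrazone formation at the neopentyl-type C1 ketone may be incomplete, and hydrazine may convert the ester into a persistent acyl hydrazide. The fallback is a radical deoxygenation and sets out from 14. NaBH4 reduces the ketone to the alcohol F4; NaH, CS2 and MeI give the xanthate F5. Bu3SnH with AIBN (Barton–McCombie) gives the deoxygenated ester F6. KOH in aqueous methanol followed by acidic work-up hydrolyses the ester and removes the silyl group, rejoining the route at 16.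

Further compounds
F1 | step 9 | trimethylsilyl enol ether of 12 (C10=C1 enol ether) | CC(O[Si](C)(C)C)=C(C)[C@H](C=C)[C@@H](CO[Si](C)(C)C(C)(C)C)CC/C=C(\COC(C)=O)C(=O)OC
F2 | step 3 | trimethylsilyl enol ether of (3R,4S)-3-ethenyl-4-{[(tert-butyldimethylsilyl)oxy]methyl}-2-methylcyclohexanone | CC1=C(O[Si](C)(C)C)CC[C@H](CO[Si](C)(C)C(C)(C)C)[C@H]1C=C
F3 | step 3 | 3-ethenyl-4-{[(tert-butyldimethylsilyl)oxy]methyl}-2-(1-hydroxyethyl)-2-methylcyclohexan-1-one (carbinol epimers) | C[C@@]1(C(C)O)C(=O)CC[C@H](CO[Si](C)(C)C(C)(C)C)[C@H]1C=C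
F4 | step 10 | C1 alcohol from reduction of 14 (carbinol epimers) | C[C@@]12C(O)CC[C@H](C(=O)OC)[C@H]1CC[C@H](CO[Si](C)(C)C(C)(C)C)[C@H]2C=C
F5 | step 10 | S-methyl xanthate of F4 | C[C@@]12C(OC(=S)SC)CC[C@H](C(=O)OC)[C@H]1CC[C@H](CO[Si](C)(C)C(C)(C)C)[C@H]2C=C
F6 | step 10 | methyl 5-ethenyl-6-{[(tert-butyldimethylsilyl)oxy]methyl}-4a-methyldecahydronaphthalene-1-carboxylate | C[C@@]12CCC[C@H](C(=O)OC)[C@H]1CC[C@H](CO[Si](C)(C)C(C)(C)C)[C@H]2C=C
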